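**Retrosynthetic overview**
1. Numbering: pyran O1, C2 (ring B), C3, C4, C5, C6; carbinol carbon C7 (ring C); chain C1'-C3' from C3 to ring A. The plan rests on C5, which carries two oxygenated one-carbon arms, C6 (bound to O1) and C7. These are read as the two CH2 groups of a 3-substituted oxetane hanging on C4.
2. The C7–ring C bond is cut first: aryl Grignard on the C7 aldehyde, reoxidation, oxazaborolidine reduction to (R)-C7, desilylation last. This leads back to the all-cis 5-hydroxymethyl pyran 18.
3. O1–C6 is the key cut. In carbinol 17 the C2 hydroxyl opens the oxetane under a chiral phosphoric acid, so the pyran and C5 arise in one step.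
4. C4–C5 is cut to a C4 alkylzinc reagent and 3-iodooxetane (nickel-catalysed Negishi coupling). C2–C3 is cut by an Evans syn-aldol whose imide carbonyl is C4.
5. The E-configured C2'=C3' bond with ring A comes from cross-metathesis of a pent-4-enoyl imide with a 4-silyloxystyrene. Rings A, B, C and the oxetane are bought, and the pyran (step 11) is the only ring built.

Key step: step 11

Abbreviations: TBS = tert-butyldimethylsilyl, TES = triethylsilyl. Pyran numbering is used for all intermediates.
Assumption: which enantiomer of the phosphoric acid is matched to the (2R,3S) substrate cannot be derived with certainty by analogy. It is chosen so that the all-cis pyran is formed. The C5 assignment of 18 would be checked by the H3/H5 NOE on the first run.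

**Step 1**
Reactants: 1 4-hydroxybenzaldehyde
Product: 2 4-(tert-butyldimethylsilyloxy)benzaldehyde
Conditions: TBSCl, imidazole, DMF, rt
Reagents that add atoms: tert-butyldimethylsilyl chloride, CC(C)(C)[Si](C)(C)Cl
Why: Imidazole-promoted silyl ether formation on a phenol, giving an aryl TBS ether that should survive the later neutral, Lewis-acidic and organometallic steps and fall to fluoride at the end.

**Step 2**
Reactants: 2 4-(tert-butyldimethylsilyloxy)benzaldehyde (part of the batch; the rest is kept for step 5)
Product: 3 tert-butyldimethyl(4-vinylphenoxy)silane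
Conditions: Ph3PCH3Br, n-BuLi, THF, 0 °C; then 2, 0 °C → rt
Reagents that add atoms: methyltriphenylphosphonium bromide, C[P+](c1ccccc1)(c1ccccc1)c1ccccc1.[Br-]
Why: Wittig methylenation of an aromatic aldehyde, with the ylide preformed from a slight deficit of base so that no free base can attack the aryl silyl ether.

**Step 3**
Reactants: 4 (R)-4-benzyloxazolidin-2-one; 5 pent-4-enoyl chloride
Product: 6 (R)-4-benzyl-3-(pent-4-enoyl)oxazolidin-2-one
Conditions: Et3N, DMAP (10 mol %), CH2Cl2, 0 °C → rt
Reagents that add atoms: none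
Why: DMAP-catalysed N-acylation of an oxazolidinone by an acid chloride, which leaves the stereocentre of the auxiliary untouched.

**Step 4**
Reactants: 6 (R)-4-benzyl-3-(pent-4-enoyl)oxazolidin-2-one; 3 tert-butyldimethyl(4-vinylphenoxy)silane
Product: 7 (R)-4-benzyl-3-[(E)-5-(4-TBSO-phenyl)pent-4-enoyl]oxazolidin-2-one
Conditions: second-generation Grubbs catalyst RuCl2(=CHPh)(PCy3)(SIMes) (5 mol %), 3 (2.5 equiv), 1,4-benzoquinone (10 mol %), CH2Cl2, 40 °C
Reagents that add atoms: none
Why: Olefin cross-metathesis of a terminal alkene with a styrene should give the conjugated 1,2-disubstituted alkene as the favoured E isomer, while the excess of 3 limits self-metathesis of 6 and benzoquinone suppresses double-bond migration by ruthenium hydrides.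

**Step 5**
Reactants: 7 (R)-4-benzyl-3-[(E)-5-(4-TBSO-phenyl)pent-4-enoyl]oxazolidin-2-one; 2 4-(tert-butyldimethylsilyloxy)benzaldehyde
Product: 10 syn-aldol imide (C2 R and C3 R; free C2 hydroxyl), via Z-boron enolate 8 (not isolated), via boron aldolate 9 (not isolated)
Conditions: Bu2BOTf, Et3N, CH2Cl2, −78 → 0 °C; 2, −78 → 0 °C; then pH 7 buffer, MeOH, 30 % H2O2, 0 °C
Reagents that add atoms: none
Why: Evans syn-aldol reaction, in which soft enolisation gives the Z-boron enolate 8 and this adds to 2 through a closed Zimmerman–Traxler chair on the enolate face left open by the benzyl group of the (R)-auxiliary, so that C2 and C3 are set together as the syn pair with the absolute configuration of the target (both R here, C3 becoming S later by a change of priorities only).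

**Step 6**
Reactants: 10 syn-aldol imide
Product: 11 C2-O-TES aldol imide (C2 R, C3 R)
Conditions: TESOTf, 2,6-lutidine, CH2Cl2, −78 → 0 °C
Reagents that add atoms: triethylsilyl triflate, CC[Si](CC)(CC)OS(=O)(=O)C(F)(F)F
Why: Silyl triflate/lutidine silylation of a secondary alcohol is fast at low temperature and too weakly basic for retro-aldol cleavage, and TES is chosen because acidic fluoride can later remove it without loss of the aryl TBS ethers.

**Step 7**
Reactants: 11 C2-O-TES aldol imide
Product: 12 (2S,4E)-5-(4-TBSO-phenyl)-2-[(R)-(4-TBSO-phenyl)(triethylsilyloxy)methyl]pent-4-en-1-ol (C4 primary alcohol; C2 R, C3 S)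
Conditions: LiBH4, MeOH (1 equiv), Et2O, 0 °C
Reagents that add atoms: none
Why: Reductive cleavage of the N-acyl oxazolidinone by hydride attack at the exocyclic carbonyl, which does not enolise C3, leaves the silyl ethers and the alkene alone and returns the auxiliary.

**Step 8**
Reactants: 12 C4 primary alcohol
Product: 13 C4 primary iodide (C2 R, C3 R by priority change; same spatial arrangement as 12)
Conditions: PPh3, I2, imidazole, CH2Cl2, 0 °C; then 12, 0 °C → rt
Reagents that add atoms: iodine, [I][I]
Why: Appel-type iodination through the alkoxyphosphonium salt with SN2 displacement at the primary C4, buffered by imidazole so that the TES ether stays.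

**Step 9**
Reactants: 13 C4 primary iodide; 14 3-iodooxetane
Product: 16 C2-O-TES ether of the oxetan-3-ylmethyl carbinol (C2 R, C3 S), via alkylzinc iodide 15 (not isolated)
Conditions: Zn dust, I2 (5 mol %), DMA, 40 °C; then 14 (1.5 equiv), NiCl2(glyme) (10 mol %), s-Bu-pybox (12 mol %), DMA, rt
Reagents that add atoms: none
Why: Zinc insertion into the primary alkyl iodide followed by nickel/pybox-catalysed alkyl–alkyl Negishi coupling with a secondary alkyl iodide forms C4–C5 under neutral conditions that spare silyl ethers, styrene and oxetane, the zinc-bearing C4 having no β-leaving group and no stereocentre arising because the future C5 still carries two identical CH2O arms.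

**Step 10**
Reactants: 16 C2-O-TES oxetane
Product: 17 (1R,2S,4E)-1,5-bis(4-TBSO-phenyl)-2-(oxetan-3-ylmethyl)pent-4-en-1-ol (C2 R, C3 S)
Conditions: HF·pyridine, pyridine, THF, 0 °C
Reagents that add atoms: none
Why: Selective silyl ether cleavage by acidic fluoride, which removes an alkyl TES ether far faster than aryl TBS ethers (these are labile to basic fluoride), while the excess pyridine keeps the medium too weakly acidic to touch the oxetane or the benzylic carbinol.

**Step 11**
Reactants: 17 oxetanyl carbinol
Product: 18 all-cis (2R,3S,5S)-2-(4-TBSO-phenyl)-3-[(E)-3-(4-TBSO-phenyl)allyl]-5-(hydroxymethyl)tetrahydropyran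
Conditions: 3,3'-bis(2,4,6-triisopropylphenyl)-1,1'-binaphthyl-2,2'-diyl hydrogen phosphate (10 mol %, whichever enantiomer gives the (5S) product), dry toluene (0.02 M), rt → 40 °C
Reagents that add atoms: none
Why: The P–OH of the acid hydrogen-bonds (partly protonates) the oxetane oxygen while its P=O accepts the proton of the C2 hydroxyl, and the C2 oxygen displaces the oxetane oxygen at one CH2 by backside SN2 attack, the release of about 25 kcal/mol of ring strain making the step irreversible. The reaction type is the known chiral-phosphoric-acid-catalysed desymmetrising opening of 3-substituted oxetanes by a tethered alcohol. The pyran closes in the 6-exo-tet mode, and the collinear O1···C6–O array holds the C5–C7 bond anti to O1, so the freed CH2OH arm is equatorial in either chair-like transition state. C5, the only new stereocentre, is defined by which diastereotopic methylene becomes C6: the all-cis isomer needs the chair with the cinnamyl chain equatorial and ring B axial, its C5 epimer the chair with ring B equatorial and the chain axial, so the substrate gives no help (its bias is, if anything, slightly adverse) and the 3,3'-aryl pocket of the matched acid enantiomer is the controlling element. C2 and C3 are retained because the C2–O bond is never broken. The step needs oxetane activation without ionisation of the electron-rich benzylic C2 carbinol or of the product ether and without intermolecular opening by the new primary alcohol, which is secured by the higher basicity and strain of the oxetane oxygen, by the silylated phenol of ring B (no para-quinone methide possible), by the weak acid in an unpolar solvent and by high dilution.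

**Step 12**
Reactants: 18 all-cis 5-hydroxymethyl pyran
Product: 19 (2R,3S,5R)-pyran-5-carbaldehyde (C7 aldehyde)
Conditions: Dess–Martin periodinane, NaHCO3, CH2Cl2, 0 °C → rt
Reagents that add atoms: none
Why: Dess–Martin oxidation under bicarbonate buffer is neutral enough to avoid enolisation of the aldehyde, which would epimerise C5 towards the more stable trans isomer or open the pyran by β-elimination of O1.

**Step 13**
Reactants: 19 C7 aldehyde; 20 (4-bromophenoxy)(tert-butyl)dimethylsilane
Product: 22 C7 carbinol bearing ring C (2R,3S,5R; both C7 epimers), via aryl Grignard reagent 21 (not isolated)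
Conditions: 20, Mg turnings, THF, 40 °C; then 19, THF, −78 °C; aqueous work-up
Reagents that add atoms: none
Why: Grignard addition to an aldehyde, in which 1,2-addition at −78 °C should outrun enolisation at C5 and no facial control is needed because C7 is reset in steps 14 and 15.

**Step 14**
Reactants: 22 C7 carbinol (epimer mixture)
Product: 23 (2R,3S,5R)-5-(4-TBSO-benzoyl) pyran (C7 aryl ketone)
Conditions: Dess–Martin periodinane, NaHCO3, CH2Cl2, 0 °C → rt
Reagents that add atoms: none
Why: Dess–Martin oxidation of a benzylic alcohol merges both C7 epimers into one ketone under buffered, non-enolising conditions that protect C5 and the β-alkoxy ketone array.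

**Step 15**
Reactants: 23 C7 aryl ketone
Product: 24 (2R,3S,5R,7R)-carbinol, tris-TBS ether of the target
Conditions: 2-methyl-CBS-oxazaborolidine (20 mol %) of the handedness that delivers (R)-C7, catecholborane, toluene, −78 → −40 °C
Reagents that add atoms: none
Why: Corey–Bakshi–Shibata reduction, in which the ketone binds to the oxazaborolidine with ring C as the large group and must receive hydride on its Si face to give (R)-C7, catecholborane replacing BH3 because it does not hydroborate the styrenyl alkene at low temperature.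

**Step 16**
Reactants: 24 tris-TBS ether
Product: 25 CNP0182155.1 (2R,3S,5R,7R; E alkene)
Conditions: TBAF, AcOH (1:1), THF, 0 °C
Reagents that add atoms: none
Why: Fluoride desilylation of the three aryl silyl ethers, buffered with acetic acid so that no free phenoxide can expel O1 at C2 or hydroxide at C7 through a para-quinone methide, which keeps both benzylic centres intact.

**Compound list**
1 | 4-hydroxybenzaldehyde | O=Cc1ccc(O)cc1 | starting material
2 | 4-(tert-butyldimethylsilyloxy)benzaldehyde | O=Cc1ccc(O[Si](C)(C)C(C)(C)C)cc1 | intermediate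
3 | tert-butyldimethyl(4-vinylphenoxy)silane | C=Cc1ccc(O[Si](C)(C)C(C)(C)C)cc1 | intermediate
4 | (R)-4-benzyloxazolidin-2-one | O=C1N[C@H](Cc2ccccc2)CO1 | starting material
5 | pent-4-enoyl chloride | C=CCCC(=O)Cl | starting material
6 | (R)-4-benzyl-3-(pent-4-enoyl)oxazolidin-2-one | C=CCCC(=O)N1C(=O)OC[C@H]1Cc1ccccc1 | intermediate
7 | (R)-4-benzyl-3-[(E)-5-(4-TBSO-phenyl)pent-4-enoyl]oxazolidin-2-one | CC(C)(C)[Si](C)(C)Oc1ccc(/C=C/CCC(=O)N2C(=O)OC[C@H]2Cc2ccccc2)cc1 | intermediate
8 | (Z)-dibutylboron enolate of 7 | CCCCB(CCCC)O/C(=C\C/C=C/c1ccc(O[Si](C)(C)C(C)(C)C)cc1)N1C(=O)OC[C@H]1Cc1ccccc1 | intermediate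
9 | dibutylboron aldolate (C2 R, C3 R) | CC(C)(C)[Si](C)(C)Oc1ccc(/C=C/C[C@@H](C(=O)N2C(=O)OC[C@H]2Cc2ccccc2)[C@@H](OB(CCCC)CCCC)c2ccc(O[Si](C)(C)C(C)(C)C)cc2)cc1 | intermediate
10 | syn-aldol imide (C2 R, C3 R) | CC(C)(C)[Si](C)(C)Oc1ccc(/C=C/C[C@@H](C(=O)N2C(=O)OC[C@H]2Cc2ccccc2)[C@@H](O)c2ccc(O[Si](C)(C)C(C)(C)C)cc2)cc1 | intermediate
11 | C2-O-TES aldol imide (C2 R, C3 R) | CC(C)(C)[Si](C)(C)Oc1ccc(/C=C/C[C@@H](C(=O)N2C(=O)OC[C@H]2Cc2ccccc2)[C@@H](O[Si](CC)(CC)CC)c2ccc(O[Si](C)(C)C(C)(C)C)cc2)cc1 | intermediate
12 | C4 primary alcohol (C2 R, C3 S) | CC(C)(C)[Si](C)(C)Oc1ccc(/C=C/C[C@@H](CO)[C@@H](O[Si](CC)(CC)CC)c2ccc(O[Si](C)(C)C(C)(C)C)cc2)cc1 | intermediate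
13 | C4 primary iodide (C2 R, C3 R) | CC(C)(C)[Si](C)(C)Oc1ccc(/C=C/C[C@@H](CI)[C@@H](O[Si](CC)(CC)CC)c2ccc(O[Si](C)(C)C(C)(C)C)cc2)cc1 | intermediate
14 | 3-iodooxetane | IC1COC1 | starting material
15 | C4 alkylzinc iodide (C2 R, C3 R) | CC(C)(C)[Si](C)(C)Oc1ccc(/C=C/C[C@@H](C[Zn]I)[C@@H](O[Si](CC)(CC)CC)c2ccc(O[Si](C)(C)C(C)(C)C)cc2)cc1 | intermediate
16 | C2-O-TES ether of the oxetan-3-ylmethyl carbinol (C2 R, C3 S) | CC(C)(C)[Si](C)(C)Oc1ccc(/C=C/C[C@@H](CC2COC2)[C@@H](O[Si](CC)(CC)CC)c2ccc(O[Si](C)(C)C(C)(C)C)cc2)cc1 | intermediate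
17 | (1R,2S,4E)-1,5-bis(4-TBSO-phenyl)-2-(oxetan-3-ylmethyl)pent-4-en-1-ol | CC(C)(C)[Si](C)(C)Oc1ccc(/C=C/C[C@@H](CC2COC2)[C@@H](O)c2ccc(O[Si](C)(C)C(C)(C)C)cc2)cc1 | intermediate
18 | all-cis (2R,3S,5S)-5-hydroxymethyl pyran | CC(C)(C)[Si](C)(C)Oc1ccc(/C=C/C[C@H]2C[C@@H](CO)CO[C@H]2c2ccc(O[Si](C)(C)C(C)(C)C)cc2)cc1 | intermediate
19 | (2R,3S,5R)-pyran-5-carbaldehyde | CC(C)(C)[Si](C)(C)Oc1ccc(/C=C/C[C@H]2C[C@@H](C=O)CO[C@H]2c2ccc(O[Si](C)(C)C(C)(C)C)cc2)cc1 | intermediate
20 | (4-bromophenoxy)(tert-butyl)dimethylsilane | Brc1ccc(O[Si](C)(C)C(C)(C)C)cc1 | starting material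
21 | 4-(tert-butyldimethylsilyloxy)phenylmagnesium bromide | Br[Mg]c1ccc(O[Si](C)(C)C(C)(C)C)cc1 | intermediate
22 | C7 carbinol, both C7 epimers (2R,3S,5R) | CC(C)(C)[Si](C)(C)Oc1ccc(/C=C/C[C@H]2C[C@@H](C(O)c3ccc(O[Si](C)(C)C(C)(C)C)cc3)CO[C@H]2c2ccc(O[Si](C)(C)C(C)(C)C)cc2)cc1 | intermediate
23 | C7 aryl ketone (2R,3S,5R) | CC(C)(C)[Si](C)(C)Oc1ccc(/C=C/C[C@H]2C[C@@H](C(=O)c3ccc(O[Si](C)(C)C(C)(C)C)cc3)CO[C@H]2c2ccc(O[Si](C)(C)C(C)(C)C)cc2)cc1 | intermediate
24 | (2R,3S,5R,7R)-carbinol, tris-TBS ether | CC(C)(C)[Si](C)(C)Oc1ccc(/C=C/C[C@H]2C[C@@H]([C@@H](O)c3ccc(O[Si](C)(C)C(C)(C)C)cc3)CO[C@H]2c2ccc(O[Si](C)(C)C(C)(C)C)cc2)cc1 | intermediate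
25 | CNP0182155.1 | Oc1ccc(/C=C/C[C@H]2C[C@@H]([C@@H](O)c3ccc(O)cc3)CO[C@H]2c2ccc(O)cc2)cc1 | target

**Step count**
Total steps: 16. Formation of the zinc and Grignard reagents is counted inside steps 9 and 13.
Longest linear sequence: 15 steps (1 → 2 → 3 → 7 → 10 → 11 → 12 → 13 → 16 → 17 → 18 → 19 → 22 → 23 → 24 → 25). Step 3 is the only side branch.

**Steps most likely to fail**

1) Step 11.
- What may go wrong: the acid may discriminate too little between the two oxetane methylenes, because it has to work against the preference of ring B for an equatorial place in the closing chair.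
- What may go wrong: a hindered secondary alcohol may open a monosubstituted oxetane only slowly. If heating is then needed, acid-induced ionisation at benzylic C2 could erase the C2/C3 cis relation.
- Fallback (sets out from 16, comes back at 18): C5 is fixed before the ring closure and apart from it.
- The oxetane of 16 is opened intermolecularly with TMSBr under a chiral squaramide hydrogen-bond donor (t-BuOMe, −78 °C), a known enantiotopos-selective halide opening of 3-substituted oxetanes. This gives the bromohydrin trimethylsilyl ether F1. The stereo-determining event is then remote from C2/C3 and needs no chair with an axial ring B.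
- HF·pyridine/pyridine removes both alkyl silyl groups to give the bromo diol F2.
- AgOTf/2,6-di-tert-butylpyridine (CH2Cl2, 0 °C → rt) closes O1–C6 by 6-exo-tet displacement of bromide to give 18. The much slower 4-exo closure by the C7 hydroxyl would only lead back to 17.

2) Step 9.
- What may go wrong: the valuable β-branched zinc reagent may be lost by protonolysis or homocoupling, transmetalation to nickel may be slow, and iodide may open the oxetane under the influence of the zinc salts.
- Fallback (sets out from 13, comes back at 16): the oxetane is built on the chain instead of being coupled to it.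
- Alkylation of dimethyl malonate (NaH, THF/DMF, 50 °C) with 13 gives the malonate F3, and LiAlH4 (Et2O, 0 °C) gives the 1,3-diol F4.
- Selective monotosylation (TsCl, Ag2O, KI cat., CH2Cl2) gives the monotosylate F5. It is a mixture at C5, and this centre disappears again on closure.
- NaH (THF, 0 °C → rt) closes the four-membered ring by Williamson 4-exo-tet displacement to give 16.

3) Step 15.
- What may go wrong: facial discrimination may be poor because both flanks of the ketone are branched.
- What may go wrong: catecholborane may reduce the electron-rich aryl ketone only slowly, leaving time for enolisation at C5 or β-elimination of O1.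
- Fallback (sets out from 19 and 20, comes back at 24, bypassing 22 and 23): C7 is set in the C–C bond-forming step by a catalytic asymmetric arylation of the aldehyde.
- Bromine–lithium exchange on 20 (n-BuLi, t-BuOMe, −78 °C) gives the aryllithium F6. ZnCl2 gives the arylzinc chloride F7, and a second equivalent of n-BuLi gives the aryl(butyl)zinc reagent F8.
- After LiCl has been masked with N,N,N',N'-tetraethylethylenediamine, (−)-3-exo-morpholinoisoborneol (10 mol %) should direct aryl transfer to the Si face of 19 and give 24 directly. The epimerisable ketone is then never made.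

**Further compounds**
F1 | step 11 | bromohydrin trimethylsilyl ether (C2 R, C3 S, C5 S; C6 bromide, C7 OTMS, C2 OTES) | CC(C)(C)[Si](C)(C)Oc1ccc(/C=C/C[C@@H](C[C@@H](CO[Si](C)(C)C)CBr)[C@@H](O[Si](CC)(CC)CC)c2ccc(O[Si](C)(C)C(C)(C)C)cc2)cc1
F2 | step 11 | bromo diol (C2 R, C3 S, C5 S) | CC(C)(C)[Si](C)(C)Oc1ccc(/C=C/C[C@@H](C[C@@H](CO)CBr)[C@@H](O)c2ccc(O[Si](C)(C)C(C)(C)C)cc2)cc1
F3 | step 9 | dimethyl malonate alkylated at C5 by 13 | CC(C)(C)[Si](C)(C)Oc1ccc(/C=C/C[C@@H](CC(C(=O)OC)C(=O)OC)[C@@H](O[Si](CC)(CC)CC)c2ccc(O[Si](C)(C)C(C)(C)C)cc2)cc1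
F4 | step 9 | 2-substituted propane-1,3-diol | CC(C)(C)[Si](C)(C)Oc1ccc(/C=C/C[C@@H](CC(CO)CO)[C@@H](O[Si](CC)(CC)CC)c2ccc(O[Si](C)(C)C(C)(C)C)cc2)cc1
F5 | step 9 | monotosylate of F4 (both C5 epimers) | CC(C)(C)[Si](C)(C)Oc1ccc(/C=C/C[C@@H](CC(CO)COS(=O)(=O)c2ccc(C)cc2)[C@@H](O[Si](CC)(CC)CC)c2ccc(O[Si](C)(C)C(C)(C)C)cc2)cc1
F6 | step 15 | 4-(tert-butyldimethylsilyloxy)phenyllithium | [Li]c1ccc(O[Si](C)(C)C(C)(C)C)cc1
F7 | step 15 | 4-(tert-butyldimethylsilyloxy)phenylzinc chloride | Cl[Zn]c1ccc(O[Si](C)(C)C(C)(C)C)cc1
F8 | step 15 | butyl[4-(tert-butyldimethylsilyloxy)phenyl]zinc | CCCC[Zn]c1ccc(O[Si](C)(C)C(C)(C)C)cc1
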